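Millimolar per minute is the unit for following the loss of target here, because the two runs differ in charge and a percent of one is not a percent of the other.

| setting | dusk | winter | flask |
|---|---|---|---|
| starting material | 0.024 M | 0.048 M | 0.024 M |
| remark | the very flask that is asked about, followed so far | run made earlier |  |
| time |  |  | 8.0 min |

- dusk (time / s: target / %, starting material / %): 20.0: 59.5, 28.7; 40.0: 78.2, 7.5; 60.0: 83.5, 0.8; 80.0: 83.8, 1.4
- winter (time / min: target / %, starting material / %): 0.833: 82.8, 4.8; 1.50: 89.2, 0; 2.50: 88.4, 1.6; 3.00: 86.6, 2.1

(each reading ± 1 percentage point)

- a reading or a percentage of target counts all its forms, free or not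

* time, not beyond 8.0 min, at which the flask holds most target
* the amount of target, in percent of the starting material charged, at that time

How fast does starting material go? Work with the fraction left: the dusk run reads 7.5 % at 40.0 s, so the logarithm of its inverse over that time gives a first-order constant of 3.89 /min.

How much of what goes becomes target? At 60.0 s the dusk run reads 83.5 % of target with 0.8 % left, a share, or selectivity, of 84.2 %.

How fast does target go? The winter run reads 89.2 % at 1.50 min and 86.6 % at 3.00 min, a fall in [target] of 0.832 mM/min. I carry this as a fixed drain on [target] per minute, a zero-order loss, which is my assumption.

In the asked flask the drain takes 0.0347 /min of the charge. Gain equals drain when the fraction left is 1.06 %, so I expect the peak at 1.17 min with 83.3 % of target.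

The forecast, which says “The target therefore seems to be slowly lost”, gives 1.4 min (1 min to 2.2 min) and 84.3 % (83 % to 85.8 %). My time is earlier.

The flask peaks at 1.35 min with 83.9 % of target.

    crystals ⇌ target, rate k1*(cs1 - [target]) while solid is left; crystals form when [target] > cs1 (solubility = 0.320 mM, k = 1.30 /s)
    target → over-reaction product (k = 0.0560 /s)
    starting material ⇌ target (K = 1.80, k = 0.0610 /s)
    target ⇌ isomer of the product (k = 0.0870 /s)
    starting material ⇌ isomer of the product (K = 5.30, k = 0.00240 /s)

At that time nearly all of the flask's target stands as crystals, 82.6 % of the charge. Run on from the peak to 8.0 min, the drain reckons 60.8 % of target, and the flask holds 57.3 %. Take a neighbour charged with 0.041 M, whose highest target is 88.1 %. Taking that highest value at the best time of the asked flask, which is my assumption, the same drain in millimolar per minute reckons 74.6 % at 8.0 min, and the neighbour holds 73.3 %.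

The data were generated by integration with made-up constants; noise was put on by code.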